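## The problem

Gnetucleistol F (19) is a 2,3-dihydrobenzofuran. Ring A carries a methoxy group at C7 and an (E)-3,5-dihydroxystyryl arm at C5; the dihydrofuran ring carries a 4-hydroxy-3,5-dimethoxyphenyl (syringyl) ring at C2 and a hydroxymethyl group at C3. The only stereocentres are the adjacent C2 (R) and C3 (S), trans to each other. C2 is a benzylic ether carbon para to a phenol and can open to a para-quinone methide and reclose, so it settles trans to C3; C3 has no such escape, and the synthesis comes down to fixing C3 in absolute terms. The free phenols (the syringol above all) are easily oxidised, the stilbene forbids hydrogenolysis and late ultraviolet light, and any carbonyl group on C3 invites enolisation and β-elimination of the ring-A phenoxide across C2–O1. The stilbene is therefore best attached last, which asks for a handle at C5 that survives everything before it. The enabling feature is that the oxygen of the C3 hydroxymethyl group stands 1,3 to C2: C2, C3, the CH2OH carbon and its oxygen are the four atoms of an oxetane fused across the C2=C3 bond of a benzofuran, and in that oxetane C2 is an acetal carbon that can trade its strained C–O bond for the C2–aryl bond.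

## Retrosynthesis

**Stilbene arm.** After the three phenols of 19 are masked as the tris-silyl ether 18, the bond cut is C5–vinyl, giving aryl bromide 14 and styrene 17 (Mizoroki–Heck). Cutting the C=C bond instead (olefination) would need a C5 aldehyde, which is photoactive and reducible; a bromide is inert to long-wavelength light, BF3, hydride at 0 °C and periodate. 14 holds both stereocentres; 17 is achiral and comes from 15 by way of 16. The forward reaction must give the E alkene and tolerate a free primary alcohol.

**Side chain.** No skeletal bond of the target is cut here. The CH2OH carbon of 14 is traced back through aldehyde 13 to the glycol 12, and further to the α-hydroxy ester 11 and its free phenol 10. The extra carbon is the price of using a glyoxylate: it makes the carbonyl a good photochemical partner, carries the auxiliary and leaves as a one-carbon fragment. The silyl group of 11 sits between arylation and cleavage because the syringol must be free for the first and masked for the second. The forward steps must return the auxiliary alcohol 4 and must not let 13 enolise.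

**C2–aryl bond.** 10 is cut between C2 and the syringyl ring, giving 2,6-dimethoxyphenol (9) as the nucleophile and oxetane acetal 8 as the C2 cation equivalent. The oxygen that leaves C2 is the oxygen of the future CH2OH group. Against a cut at O1–C2 or C3–C3a, this one brings in the whole aryl ring from a commodity phenol without protection and derives C2 from C3. The forward reaction must attack para to the hydroxyl of 9, add anti to the C3 side chain, and avoid loss of the C3 proton.

**Key [2+2].** 8 is cut at two bonds, C3 to the carbinol carbon and C2 to the oxetane oxygen, giving benzofuran 3 and glyoxylate 7. An aldol route to the same bonds would go through a benzofuran-2(3H)-one whose C3 proton is acidic; the photochemical cut makes both bonds on one face and needs no base. Both partners are flat in their reacting parts and two steps from commercial material. The forward reaction must control regiochemistry, the face of 3, and chemoselectivity for the carbonyl over the aryl bromide.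

**Partners.** 3 is taken back through the aryloxyacetic acid 2 to 5-bromo-2-hydroxy-3-methoxybenzaldehyde (1), by cutting the furan C2–C3 bond. 7 comes from (−)-8-phenylmenthol (4) through acrylate 5 and its ozonide 6. These are standard reactions on commercial compounds.

## Roads not taken

Alternative 1: Ring A is cut at C3a–C7a and C4–C5, back to the alkynyl pyridazinyl ether A2. On heating, the tethered alkyne would add across C3 and C6 of the pyridazine and lose N2 to give the silyl-protected 5-chloro dihydrobenzofuran A1.
- Merits: both stereocentres are made in an open chain before the key step, the tether fixes regiochemistry, the pyridazine programmes the ring-A pattern, and C3 already has the right carbon count. In stereochemical certainty before the key step this road is better than the chosen one, which rests on an untested facial selectivity.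
- Weak points: a pyridazine made electron-richer by a methoxy group is a poor azadiene for an unactivated alkyne, so temperatures near 200 °C are expected. At that temperature the benzylic C–O bond of A2, attached to a good heteroaryloxy leaving group, can ionise or eliminate, and the propargylic C–H can isomerise; both erase the centres set beforehand. The chloride of A1 is a weaker Heck handle than bromide, and A2 needs a multi-step anti-selective synthesis.
- Comparison: the chosen plan sets against it a ring-forming step near room temperature, partners two steps from commercial material, and diastereomers that can be separated if the selectivity is imperfect.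

Alternative 2: The C3–C3a bond is cut, back to the (2R)-flavanone A4. With PhI(OAc)2 and H2SO4 in trimethyl orthoformate, ring A would shift from the carbonyl carbon to C3 and contract the pyranone to the trans methyl ester A3.
- Merits: this ring contraction is established on flavanones for exactly this skeleton, enantioenriched flavanones are accessible by catalytic conjugate addition, and A3 needs only reduction of the ester. In precedent and in steps after the key step this road is better.
- Weak points: the migrating ring A is deactivated by bromine, while the dimethoxy-substituted B ring, even as its pivalate, is the more electron-rich ring and can migrate instead or be oxidised by trivalent iodine. A4 can racemise at C2 by retro-oxa-Michael opening in strong acid. A3 carries the enolisable C3 ester next to the C2–O1 leaving group.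
- Comparison: the chosen plan sets against it that no racemisable centre exists before its key step, that the B ring arrives unprotected from 9 and never meets a strong oxidant while free, and that C2 is made under the control of an already secure C3.

Alternative 3: The O1–C2 bond is cut, back to the open bisphenol A6. A flavoprotein oxidase of the vanillyl alcohol oxidase or eugenol oxidase class would remove hydride from the benzylic CH2 para to the syringyl phenol. The ring-A phenol would then add to the para-quinone methide A7 and give the bromo alcohol A5.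
- Merits: no protecting groups, oxygen as oxidant, water as solvent, and a product two steps from the target. In step economy and mildness this is the best of the four.
- Weak points: these oxidases are known for small 4-alkyl and 4-allyl phenols, and acceptance of the branched diaryl substrate A6 would have to be engineered. The enzyme normally hydrates its quinone methide, or deprotonates it, which here would erase C3. The stereocentre of A6 must still be made by separate asymmetric chemistry, so the central problem is moved, not solved.
- Comparison: the chosen plan sets against it a key step whose reaction class is known on benzofurans and which itself creates the C3 configuration.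

Key step: step 5

Assumption: the s-trans dicarbonyl conformer of 7 is taken to react and the phenyl ring of the (−)-auxiliary to shield one face of the ester-substituted radical centre, which predicts the 2R exo adduct 8; this sense is not established for this pair of partners, and (+)-8-phenylmenthol would replace 4 in steps 3 to 5 if the opposite sense were found.

Step 1
Reactants: 1 5-bromo-2-hydroxy-3-methoxybenzaldehyde
Product: 2 2-(4-bromo-2-formyl-6-methoxyphenoxy)acetic acid
Conditions: ClCH2CO2H, NaOH, H2O, reflux; then HCl
Reagents that add atoms: chloroacetic acid, OC(=O)CCl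
Why: Williamson ether synthesis: the phenoxide of 1 displaces chloride from chloroacetate and acidification gives the aryloxyacetic acid; the aldehyde has no enolisable position and is left alone.

Step 2
Reactants: 2 2-(4-bromo-2-formyl-6-methoxyphenoxy)acetic acid
Product: 3 5-bromo-7-methoxy-1-benzofuran
Conditions: NaOAc, Ac2O, AcOH, 140 °C
Reagents that add atoms: none
Why: Intramolecular Perkin-type condensation: the mixed anhydride of 2 enolises and adds to the ortho aldehyde, and the β-acyloxy acid so formed loses CO2 and acetate to give the benzofuran unsubstituted at C2 and C3, the classical conversion of 2-formylphenoxyacetic acids.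

Step 3
Reactants: 4 (−)-8-phenylmenthol
Product: 5 (−)-8-phenylmenthyl acrylate
Conditions: CH2=CHCOCl, Et3N, DMAP (cat.), CH2Cl2, 0 °C
Reagents that add atoms: acryloyl chloride, C=CC(=O)Cl
Why: DMAP-catalysed acylation of the hindered secondary alcohol; the three stereocentres of the auxiliary are not involved.

Step 4
Reactants: 5 (−)-8-phenylmenthyl acrylate
Product: 7 (−)-8-phenylmenthyl glyoxylate, via ozonide 6 (not isolated)
Conditions: O3, CH2Cl2, −78 °C; then Me2S, −78 °C → rt; non-aqueous work-up, 4 Å MS
Reagents that add atoms: ozone, [O-][O+]=O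
Why: Ozonolysis of the terminal alkene: cycloaddition and recombination give ozonide 6, which Me2S reduces to the aldehyde and formaldehyde; water is excluded because the photoreaction needs the free aldehyde and not its hydrate.

Step 5
Reactants: 3 5-bromo-7-methoxy-1-benzofuran; 7 (−)-8-phenylmenthyl glyoxylate
Product: 8 (−)-8-phenylmenthyl (2R,2aS,7aS)-4-bromo-6-methoxy-2a,7a-dihydro-2H-oxeto[2,3-b][1]benzofuran-2-carboxylate (oxetane cis-fused across the benzofuran C2=C3 bond, oxetane oxygen on the acetal carbon, ester exo)
Conditions: hν (λ ≥ 340 nm), 3 (3 equiv), PhH, 10 °C, Ar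
Reagents that add atoms: none
Why: Paternò–Büchi reaction, the closest precedent being the photocycloaddition of furans and benzofurans to aldehydes and to glyoxylates of chiral alcohols: light above 340 nm should be absorbed only by 7, whose n,π* triplet adds through oxygen to C2 of the enol-ether double bond of 3 and gives the triplet 1,4-biradical with the radical at benzylic C3. After spin inversion the oxetane is closed by recombination of the C3 radical with the ester-substituted radical carbon (the second bond of a stepwise [2+2]); a four-membered ring can only be cis-fused to the five-membered ring, which ties the two ring-fusion centres to each other. The configuration of the ester-bearing carbon (2R) is set in this closure: the planar, ester-conjugated radical is covered on one face by the phenyl ring of the auxiliary and bonds to C3 through the open face. The preference for closure with the ester on the convex (exo) side then translates that configuration into the choice of benzofuran face, so 2aS and 7aS follow from auxiliary shielding and exo closure acting together, and a biradical on the other face, which would have to close endo or on the shielded side, is expected largely to fall back to 3 and 7. The selectivity the route needs is this facial one, since C2a becomes C3 of the target; exo and endo adducts on the same face converge later, whereas adducts on the opposite face are diastereomers of 8 and are to be removed by chromatography on Et3N-deactivated silica. Regiochemistry rests on the stability of the benzylic biradical, and chemoselectivity on the wavelength (the aryl bromide is not excited) and on the excess of 3, which should outrun Norrish γ-hydrogen abstraction within 7.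

Step 6
Reactants: 8 the oxetane acetal; 9 2,6-dimethoxyphenol
Product: 10 (−)-8-phenylmenthyl (2R)-2-[(2R,3S)-5-bromo-2-(4-hydroxy-3,5-dimethoxyphenyl)-7-methoxy-2,3-dihydro-1-benzofuran-3-yl]-2-hydroxyacetate
Conditions: 9 (5 equiv), BF3·OEt2 (0.5 equiv), CH2Cl2, −78 → −40 °C
Reagents that add atoms: none
Why: Proposed new method: BF3 should bind the strained oxetane oxygen of 8 and ionise the acetal C–O bond with release of ring strain to a 2,3-dihydrobenzofuran-2-yl oxocarbenium ion; C4 of 9, para to its free hydroxyl, attacks on the face opposite the C3 side chain (then a bulky boron-bound alkoxide), which sets C2 as R and trans to C3, and proton loss restores the phenol and frees the Lewis acid. Excess 9 at low temperature is meant to outrun loss of the C3 proton to an aromatic benzofuran, and a cis isomer could still equilibrate to trans through the para-quinone methide. The closest known reaction types are the Lewis-acid Friedel–Crafts C-arylation of cyclic acetals by phenols (aryl C-glycoside formation) and the acid-promoted opening of furan–carbonyl photoadduct oxetanes by oxygen nucleophiles.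

Step 7
Reactants: 10 the phenolic α-hydroxy ester
Product: 11 (−)-8-phenylmenthyl (2R)-2-[(2R,3S)-5-bromo-2-{3,5-dimethoxy-4-[(triisopropylsilyl)oxy]phenyl}-7-methoxy-2,3-dihydro-1-benzofuran-3-yl]-2-hydroxyacetate
Conditions: TIPSCl, imidazole, DMF, 0 °C → rt
Reagents that add atoms: chlorotri(propan-2-yl)silane (TIPSCl), CC(C)[Si](Cl)(C(C)C)C(C)C
Why: Silyl ether formation at the phenol; the bulky silyl chloride should leave untouched the secondary alcohol, which is flanked by the branched C3 and the hindered ester, and the aryl silyl ether masks the syringol against periodate in step 9.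

Step 8
Reactants: 11 the silylated α-hydroxy ester
Product: 12 (1R)-1-[(2R,3S)-5-bromo-2-{3,5-dimethoxy-4-[(triisopropylsilyl)oxy]phenyl}-7-methoxy-2,3-dihydro-1-benzofuran-3-yl]ethane-1,2-diol
Conditions: LiAlH4, THF, 0 °C → rt
Reagents that add atoms: none
Why: Hydride reduction of the ester to the primary alcohol, which also returns the auxiliary alcohol 4 for reuse; the aryl bromide and the aryl silyl ether are inert at this temperature and no stereocentre is touched.

Step 9
Reactants: 12 the 1,2-diol
Product: 14 [(2R,3S)-5-bromo-2-{3,5-dimethoxy-4-[(triisopropylsilyl)oxy]phenyl}-7-methoxy-2,3-dihydro-1-benzofuran-3-yl]methanol, via aldehyde 13 (not isolated)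
Conditions: NaIO4, NaH2PO4/Na2HPO4 (pH 7), THF–H2O, 0 °C; then NaBH4, 0 °C
Reagents that add atoms: none
Why: Malaprade glycol cleavage followed by borohydride reduction in the same flask; aldehyde 13 is α-aryl and β-aryloxy, so it is reduced at once to forestall enolisation and β-elimination across C2–O1. C3 keeps its configuration, and the trans arrangement is also the thermodynamic one.

Step 10
Reactants: 15 3,5-dihydroxybenzaldehyde
Product: 16 3,5-bis[(tert-butyldimethylsilyl)oxy]benzaldehyde
Conditions: TBSCl, imidazole, DMF, rt
Reagents that add atoms: tert-butylchlorodimethylsilane (TBSCl), CC(C)(C)[Si](C)(C)Cl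
Why: Standard silylation of both phenols, which removes the acidic protons before the ylide is used.

Step 11
Reactants: 16 3,5-bis[(tert-butyldimethylsilyl)oxy]benzaldehyde
Product: 17 1-ethenyl-3,5-bis[(tert-butyldimethylsilyl)oxy]benzene
Conditions: Ph3PCH3Br, KOtBu, THF, 0 °C → rt
Reagents that add atoms: methyltriphenylphosphonium bromide, C[P+](c1ccccc1)(c1ccccc1)c1ccccc1.[Br-]
Why: Wittig methylenation of an aromatic aldehyde by the unstabilised ylide; no stereochemical issue arises for a terminal alkene.

Step 12
Reactants: 14 the bromo alcohol; 17 the bis-silylated styrene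
Product: 18 [(2R,3S)-5-{(E)-2-[3,5-bis(tert-butyldimethylsilyloxy)phenyl]ethenyl}-2-{3,5-dimethoxy-4-[(triisopropylsilyl)oxy]phenyl}-7-methoxy-2,3-dihydro-1-benzofuran-3-yl]methanol
Conditions: Pd(OAc)2 (5 mol %), P(o-tol)3 (15 mol %), Et3N, DMF, 100 °C
Reagents that add atoms: none
Why: Mizoroki–Heck reaction: zerovalent palladium inserts into the unhindered C5–Br bond, the aryl group adds to the terminal carbon of 17, and syn β-hydride elimination gives the E stilbene; the free primary alcohol and the aryl silyl ethers are tolerated by the amine base.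

Step 13
Reactants: 18 the tris-silylated stilbene
Product: 19 gnetucleistol F, 5-[(E)-2-[(2R,3S)-3-(hydroxymethyl)-2-(4-hydroxy-3,5-dimethoxyphenyl)-7-methoxy-2,3-dihydro-1-benzofuran-5-yl]ethenyl]benzene-1,3-diol
Conditions: Bu4NF, AcOH, THF, 0 °C → rt
Reagents that add atoms: none
Why: Fluoride cleaves the three aryl silyl ethers; the acetic acid buffer keeps the phenols protonated, which guards against quinone-methide opening at C2 and against air oxidation of the phenoxides.

## Compound list

1 | 5-bromo-2-hydroxy-3-methoxybenzaldehyde | COc1cc(Br)cc(C=O)c1O | starting material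
2 | 2-(4-bromo-2-formyl-6-methoxyphenoxy)acetic acid | COc1cc(Br)cc(C=O)c1OCC(=O)O | intermediate
3 | 5-bromo-7-methoxy-1-benzofuran | COc1cc(Br)cc2ccoc12 | intermediate
4 | (−)-8-phenylmenthol, (1R,2S,5R)-5-methyl-2-(2-phenylpropan-2-yl)cyclohexan-1-ol | C[C@@H]1CC[C@H]([C@@H](C1)O)C(C)(C)c2ccccc2 | starting material
5 | (−)-8-phenylmenthyl acrylate, (1R,2S,5R)-5-methyl-2-(2-phenylpropan-2-yl)cyclohexyl prop-2-enoate | C[C@@H]1CC[C@H]([C@@H](C1)OC(=O)C=C)C(C)(C)c2ccccc2 | intermediate
6 | (−)-8-phenylmenthyl 1,2,4-trioxolane-3-carboxylate (ozonide of 5, both epimers at the trioxolane carbon) | C[C@@H]1CC[C@H]([C@@H](C1)OC(=O)C3OCOO3)C(C)(C)c2ccccc2 | intermediate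
7 | (−)-8-phenylmenthyl glyoxylate, (1R,2S,5R)-5-methyl-2-(2-phenylpropan-2-yl)cyclohexyl 2-oxoacetate | C[C@@H]1CC[C@H]([C@@H](C1)OC(=O)C=O)C(C)(C)c2ccccc2 | intermediate
8 | (1R,2S,5R)-5-methyl-2-(2-phenylpropan-2-yl)cyclohexyl (2R,2aS,7aS)-4-bromo-6-methoxy-2a,7a-dihydro-2H-oxeto[2,3-b][1]benzofuran-2-carboxylate (C2a is benzofuran C3, C7a is benzofuran C2; ester exo) | C[C@@H]1CC[C@H]([C@@H](C1)OC(=O)[C@@H]3O[C@H]4Oc5c(OC)cc(Br)cc5[C@@H]34)C(C)(C)c2ccccc2 | intermediate
9 | 2,6-dimethoxyphenol | COc1cccc(OC)c1O | starting material
10 | (1R,2S,5R)-5-methyl-2-(2-phenylpropan-2-yl)cyclohexyl (2R)-2-[(2R,3S)-5-bromo-2-(4-hydroxy-3,5-dimethoxyphenyl)-7-methoxy-2,3-dihydro-1-benzofuran-3-yl]-2-hydroxyacetate | COc1cc([C@@H]2Oc3c(OC)cc(Br)cc3[C@H]2[C@@H](O)C(=O)O[C@@H]4C[C@H](C)CC[C@H]4C(C)(C)c5ccccc5)cc(OC)c1O | intermediate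
11 | (1R,2S,5R)-5-methyl-2-(2-phenylpropan-2-yl)cyclohexyl (2R)-2-[(2R,3S)-5-bromo-2-{3,5-dimethoxy-4-[(triisopropylsilyl)oxy]phenyl}-7-methoxy-2,3-dihydro-1-benzofuran-3-yl]-2-hydroxyacetate | COc1cc([C@@H]2Oc3c(OC)cc(Br)cc3[C@H]2[C@@H](O)C(=O)O[C@@H]4C[C@H](C)CC[C@H]4C(C)(C)c5ccccc5)cc(OC)c1O[Si](C(C)C)(C(C)C)C(C)C | intermediate
12 | (1R)-1-[(2R,3S)-5-bromo-2-{3,5-dimethoxy-4-[(triisopropylsilyl)oxy]phenyl}-7-methoxy-2,3-dihydro-1-benzofuran-3-yl]ethane-1,2-diol | COc1cc([C@@H]2Oc3c(OC)cc(Br)cc3[C@H]2[C@@H](O)CO)cc(OC)c1O[Si](C(C)C)(C(C)C)C(C)C | intermediate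
13 | (2R,3R)-5-bromo-2-{3,5-dimethoxy-4-[(triisopropylsilyl)oxy]phenyl}-7-methoxy-2,3-dihydro-1-benzofuran-3-carbaldehyde (same spatial arrangement as 14) | COc1cc([C@@H]2Oc3c(OC)cc(Br)cc3[C@H]2C=O)cc(OC)c1O[Si](C(C)C)(C(C)C)C(C)C | intermediate
14 | [(2R,3S)-5-bromo-2-{3,5-dimethoxy-4-[(triisopropylsilyl)oxy]phenyl}-7-methoxy-2,3-dihydro-1-benzofuran-3-yl]methanol | COc1cc([C@@H]2Oc3c(OC)cc(Br)cc3[C@H]2CO)cc(OC)c1O[Si](C(C)C)(C(C)C)C(C)C | intermediate
15 | 3,5-dihydroxybenzaldehyde | O=Cc1cc(O)cc(O)c1 | starting material
16 | 3,5-bis[(tert-butyldimethylsilyl)oxy]benzaldehyde | O=Cc1cc(O[Si](C)(C)C(C)(C)C)cc(O[Si](C)(C)C(C)(C)C)c1 | intermediate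
17 | 1-ethenyl-3,5-bis[(tert-butyldimethylsilyl)oxy]benzene | C=Cc1cc(O[Si](C)(C)C(C)(C)C)cc(O[Si](C)(C)C(C)(C)C)c1 | intermediate
18 | [(2R,3S)-5-{(E)-2-[3,5-bis(tert-butyldimethylsilyloxy)phenyl]ethenyl}-2-{3,5-dimethoxy-4-[(triisopropylsilyl)oxy]phenyl}-7-methoxy-2,3-dihydro-1-benzofuran-3-yl]methanol | COc1cc([C@@H]2Oc3c(OC)cc(/C=C/c4cc(O[Si](C)(C)C(C)(C)C)cc(O[Si](C)(C)C(C)(C)C)c4)cc3[C@H]2CO)cc(OC)c1O[Si](C(C)C)(C(C)C)C(C)C | intermediate
19 | gnetucleistol F, 5-[(E)-2-[(2R,3S)-3-(hydroxymethyl)-2-(4-hydroxy-3,5-dimethoxyphenyl)-7-methoxy-2,3-dihydro-1-benzofuran-5-yl]ethenyl]benzene-1,3-diol | COc1cc([C@@H]2Oc3c(OC)cc(/C=C/c4cc(O)cc(O)c4)cc3[C@H]2CO)cc(OC)c1O | target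

## Step count and least certain steps

Total: 13 steps. Longest linear sequence: 9 steps (1, 2, 5, 6, 7, 8, 9, 12, 13 from compound 1; the branch from 4 through steps 3 and 4 is equally long).

**Step 6 (arylation, proposed new method).** The most likely failure is loss of the C3 proton from the oxocarbenium ion, which gives an aromatic benzofuran and erases C3, because that proton is acidified by the adjacent cation. A lesser risk is attack through the phenol oxygen or through C3 of 9, which is activated by two methoxy groups.
Fallback with known chemistry, from 8 to 11: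
- 8 is hydrolysed with dilute HCl in THF–H2O at 0 °C (the known acid opening of such photoadducts) to the 2-hydroxy-2,3-dihydrobenzofuran lactol F1.
- Commercial 4-bromo-2,6-dimethoxyphenol is silylated to (4-bromo-2,6-dimethoxyphenoxy)triisopropylsilane F2 and converted with Mg in THF into the arylmagnesium bromide F3.
- Excess F3 adds at −78 °C to the aldehyde form of F1, leaving the hindered auxiliary ester alone, to give the open triol F4 as a mixture of benzylic carbinol epimers.
- Catalytic TsOH in CH2Cl2 at 0 °C closes O1–C2 through the para-silyloxybenzyl cation under thermodynamic trans control and gives 11, so step 7 is skipped.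

**Step 5 (key step).** The most likely failure is poor discrimination between the two benzofuran faces, or diastereomers too close to separate on deactivated silica. The auxiliary sits four atoms from the first-formed bond and acts only at the ring-closure stage. Low conversion through γ-hydrogen abstraction is a second risk.
Fallback, from 3 to 12:
- 3 is irradiated with commercial ethyl glyoxylate to give the racemic exo oxetane ethyl ester F5.
- The conditions of step 6 give the racemic ethyl α-hydroxy ester F6, a robust phenol.
- Preparative chromatography on a chiral stationary phase gives the (2R)-configured ethyl ester with the (2R,3S) ring, F7.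
- Silylation as in step 7 gives the silyl ether F8, and LiAlH4 as in step 8 gives 12.

**Step 9 (cleavage and reduction).** The likely failure is enolisation of aldehyde 13 under the basic borohydride and β-elimination of the ring-A phenoxide, which opens the dihydrofuran and destroys both centres.
Fallback, from 12 to 14: after the same NaIO4 cleavage and a quick extraction, crude 13 is oxidised under weakly acidic Pinnick conditions (NaClO2, NaH2PO4, 2-methyl-2-butene, t-BuOH–H2O) to the 3-carboxylic acid F9. Its carboxylate resists enolisation, and BH3·THF at 0 °C reduces it to 14.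

**Step 12 (Heck coupling).** The likely failure is slow oxidative addition into the electron-rich aryl bromide, so that at the temperature needed the silyl ethers are lost or 17 oligomerises; arylation at the internal alkene carbon is a lesser risk.
Fallback, from 14 to 18: Suzuki–Miyaura vinylation of 14 (CH2=CHBF3K, PdCl2(dppf), Et3N, n-PrOH, 80 °C) gives the 5-ethenyl compound F10. Olefin cross-metathesis of F10 with 17 (second-generation Grubbs catalyst, CH2Cl2, 40 °C) gives the E stilbene 18.

**Step 2 (benzofuran formation).** The likely failure is cyclisation without decarboxylation, or resinification of the aldehyde in hot anhydride.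
Fallback, from 1 to 3: 1 is heated with ethyl bromoacetate and K2CO3 in DMF to give ethyl 5-bromo-7-methoxy-1-benzofuran-2-carboxylate F11 by O-alkylation and aldol condensation. Saponification with NaOH gives the acid F12, and Cu powder in quinoline at 200 °C decarboxylates it to 3.

## Further compounds

F1 | step 6 | (1R,2S,5R)-5-methyl-2-(2-phenylpropan-2-yl)cyclohexyl (2R)-2-[(3S)-5-bromo-2-hydroxy-7-methoxy-2,3-dihydro-1-benzofuran-3-yl]-2-hydroxyacetate (lactol, both C2 anomers) | OC1Oc2c(OC)cc(Br)cc2[C@H]1[C@@H](O)C(=O)O[C@@H]3C[C@H](C)CC[C@H]3C(C)(C)c4ccccc4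
F2 | step 6 | (4-bromo-2,6-dimethoxyphenoxy)tri(propan-2-yl)silane | COc1cc(Br)cc(OC)c1O[Si](C(C)C)(C(C)C)C(C)C
F3 | step 6 | bromo{3,5-dimethoxy-4-[(triisopropylsilyl)oxy]phenyl}magnesium | COc1cc([Mg]Br)cc(OC)c1O[Si](C(C)C)(C(C)C)C(C)C
F4 | step 6 | (1R,2S,5R)-5-methyl-2-(2-phenylpropan-2-yl)cyclohexyl (2R,3R)-3-(5-bromo-2-hydroxy-3-methoxyphenyl)-4-{3,5-dimethoxy-4-[(triisopropylsilyl)oxy]phenyl}-2,4-dihydroxybutanoate (both C4 epimers) | COc1cc(C(O)[C@@H](c2cc(Br)cc(OC)c2O)[C@@H](O)C(=O)O[C@@H]3C[C@H](C)CC[C@H]3C(C)(C)c4ccccc4)cc(OC)c1O[Si](C(C)C)(C(C)C)C(C)C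
F5 | step 5 | ethyl rac-(2R,2aS,7aS)-4-bromo-6-methoxy-2a,7a-dihydro-2H-oxeto[2,3-b][1]benzofuran-2-carboxylate (racemate, ester exo) | CCOC(=O)[C@@H]1O[C@H]2Oc3c(OC)cc(Br)cc3[C@@H]12.CCOC(=O)[C@H]1O[C@@H]2Oc3c(OC)cc(Br)cc3[C@H]12
F6 | step 5 | ethyl rac-(2R)-2-[(2R,3S)-5-bromo-2-(4-hydroxy-3,5-dimethoxyphenyl)-7-methoxy-2,3-dihydro-1-benzofuran-3-yl]-2-hydroxyacetate (racemate) | COc1cc([C@@H]2Oc3c(OC)cc(Br)cc3[C@H]2[C@@H](O)C(=O)OCC)cc(OC)c1O.COc1cc([C@H]2Oc3c(OC)cc(Br)cc3[C@@H]2[C@H](O)C(=O)OCC)cc(OC)c1O
F7 | step 5 | ethyl (2R)-2-[(2R,3S)-5-bromo-2-(4-hydroxy-3,5-dimethoxyphenyl)-7-methoxy-2,3-dihydro-1-benzofuran-3-yl]-2-hydroxyacetate | COc1cc([C@@H]2Oc3c(OC)cc(Br)cc3[C@H]2[C@@H](O)C(=O)OCC)cc(OC)c1O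
F8 | step 5 | ethyl (2R)-2-[(2R,3S)-5-bromo-2-{3,5-dimethoxy-4-[(triisopropylsilyl)oxy]phenyl}-7-methoxy-2,3-dihydro-1-benzofuran-3-yl]-2-hydroxyacetate | COc1cc([C@@H]2Oc3c(OC)cc(Br)cc3[C@H]2[C@@H](O)C(=O)OCC)cc(OC)c1O[Si](C(C)C)(C(C)C)C(C)C
F9 | step 9 | (2R,3R)-5-bromo-2-{3,5-dimethoxy-4-[(triisopropylsilyl)oxy]phenyl}-7-methoxy-2,3-dihydro-1-benzofuran-3-carboxylic acid | COc1cc([C@@H]2Oc3c(OC)cc(Br)cc3[C@H]2C(=O)O)cc(OC)c1O[Si](C(C)C)(C(C)C)C(C)C
F10 | step 12 | [(2R,3S)-2-{3,5-dimethoxy-4-[(triisopropylsilyl)oxy]phenyl}-5-ethenyl-7-methoxy-2,3-dihydro-1-benzofuran-3-yl]methanol | COc1cc([C@@H]2Oc3c(OC)cc(C=C)cc3[C@H]2CO)cc(OC)c1O[Si](C(C)C)(C(C)C)C(C)C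
F11 | step 2 | ethyl 5-bromo-7-methoxy-1-benzofuran-2-carboxylate | CCOC(=O)c1cc2cc(Br)cc(OC)c2o1
F12 | step 2 | 5-bromo-7-methoxy-1-benzofuran-2-carboxylic acid | OC(=O)c1cc2cc(Br)cc(OC)c2o1
A1 | alternative 1 | trans-(2R,3S)-5-chloro-3-[(tert-butyldimethylsilyloxy)methyl]-7-methoxy-2-[3,5-dimethoxy-4-(triisopropylsilyloxy)phenyl]-2,3-dihydro-1-benzofuran | COc1cc([C@@H]2Oc3c(OC)cc(Cl)cc3[C@H]2CO[Si](C)(C)C(C)(C)C)cc(OC)c1O[Si](C(C)C)(C(C)C)C(C)C
A2 | alternative 1 | 6-chloro-4-methoxy-3-{[(1R,2S)-2-[(tert-butyldimethylsilyloxy)methyl]-1-[3,5-dimethoxy-4-(triisopropylsilyloxy)phenyl]but-3-yn-1-yl]oxy}pyridazine | COc1cc([C@H](Oc2nnc(Cl)cc2OC)[C@H](CO[Si](C)(C)C(C)(C)C)C#C)cc(OC)c1O[Si](C(C)C)(C(C)C)C(C)C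
A3 | alternative 2 | methyl trans-(2R,3R)-5-bromo-2-[3,5-dimethoxy-4-(pivaloyloxy)phenyl]-7-methoxy-2,3-dihydro-1-benzofuran-3-carboxylate | COc1cc([C@@H]2Oc3c(OC)cc(Br)cc3[C@H]2C(=O)OC)cc(OC)c1OC(=O)C(C)(C)C
A4 | alternative 2 | (2R)-6-bromo-8-methoxy-2-[3,5-dimethoxy-4-(pivaloyloxy)phenyl]-2,3-dihydro-4H-chromen-4-one | COc1cc([C@H]2CC(=O)c3cc(Br)cc(OC)c3O2)cc(OC)c1OC(=O)C(C)(C)C
A5 | alternative 3 | [(2R,3S)-5-bromo-2-(4-hydroxy-3,5-dimethoxyphenyl)-7-methoxy-2,3-dihydro-1-benzofuran-3-yl]methanol | COc1cc([C@@H]2Oc3c(OC)cc(Br)cc3[C@H]2CO)cc(OC)c1O
A6 | alternative 3 | (2S)-2-(5-bromo-2-hydroxy-3-methoxyphenyl)-3-(4-hydroxy-3,5-dimethoxyphenyl)propan-1-ol | COc1cc(C[C@H](CO)c2cc(Br)cc(OC)c2O)cc(OC)c1O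
A7 | alternative 3 | 4-[(2S)-2-(5-bromo-2-hydroxy-3-methoxyphenyl)-3-hydroxypropylidene]-2,6-dimethoxycyclohexa-2,5-dien-1-one | COC1=CC(=C[C@H](CO)c2cc(Br)cc(OC)c2O)C=C(OC)C1=O
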